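**Strategy**

Everything rests on cutting the six-membered ring between C4', the carbinol carbon carrying CH3, and its neighbour C5', the future CHBr carbon. Two adjacent oxygenated ring carbons of this kind correspond to an α-ketol, so the ring (C1'–C6') can be closed by joining an aldehyde carbon (C5') to a methyl ketone carbon (C4') with inverted polarity. One carbene-catalysed operation forms the C4'–C5' bond, the ring and the tertiary carbinol. Its precursor is an acyclic (S)-3-alkenyl-6-oxoheptanal that already holds the C1' stereocentre, the E C9=C10 alkene and C8 as a 4-methoxybenzyl ether; bromine and the chiral-pool C1–C7 carbinol unit follow afterwards.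

Key step: step 7

Atom labels: the side chain is C1–C10 counted from the isopropylidene end (C6 is the chain carbinol, C7=C8 and C9=C10 form the diene, C10 is bonded to the ring). The ring is C1'–C6' (C1' methine, C4' carbinol, C5' CHBr). The target is 6S,7E,9E,1'S,4'R,5'S; side chain, ring hydroxyl and bromine are all cis (OH axial, the other two equatorial).

Assumption: commercial (R)-2-methylglycidol is of high enantiomeric purity (otherwise it is upgraded by recrystallising its 4-nitrobenzoate before use).

Design remark: C8 is carried as a PMB ether and not as a silyl ether, because both tertiary hydroxyls are later silylated and C8 must then be unmasked alone.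

**Route**

Step 1
Reactants: 1 but-2-yn-1-ol
Product: 2 1-[(but-2-yn-1-yloxy)methyl]-4-methoxybenzene
Conditions: NaH, 4-methoxybenzyl chloride, DMF, 0 °C to rt
Reagents that add atoms: 4-methoxybenzyl chloride, COc1ccc(CCl)cc1
Why: Williamson ether synthesis on the primary propargylic alkoxide; the PMB ether should survive every step up to its oxidative removal in step 12 and is orthogonal to the triethylsilyl ethers used later.

Step 2
Reactants: 2 1-[(but-2-yn-1-yloxy)methyl]-4-methoxybenzene
Product: 3 2-[(2Z)-4-[(4-methoxyphenyl)methoxy]but-2-en-2-yl]-4,4,5,5-tetramethyl-1,3,2-dioxaborolane (Z by the CIP rules because CH3 outranks B; boron is trans to the CH2O group)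
Conditions: B2pin2 (1.1 equiv), CuCl (5 mol %), PCy3 (6 mol %), NaOt-Bu (10 mol %), MeOH (2 equiv), toluene, rt
Reagents that add atoms: bis(pinacolato)diboron, CC1(C)OB(OC1(C)C)B1OC(C)(C)C(C)(C)O1
Why: Copper-catalysed formal hydroboration (syn borylcupration, then protonation of the C–Cu bond with retention) should place copper on the alkyne carbon next to the inductively withdrawing CH2O group and boron on the methyl-bearing carbon, so boron ends trans to CH2O, the geometry that becomes the E C9=C10 alkene.

Step 3
Reactants: 4 hex-5-en-2-one; 5 propan-2-yl prop-2-enoate (isopropyl acrylate)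
Product: 6 propan-2-yl (2E)-6-oxohept-2-enoate
Conditions: second-generation Grubbs catalyst (2 mol %), 5 (3 equiv), CH2Cl2, 40 °C
Reagents that add atoms: isopropyl acrylate 5, C=CC(=O)OC(C)C
Why: Olefin cross-metathesis of an unhindered terminal alkene with an acrylate pairs selectively and should give the E-enoate; the isopropyl ester is chosen because bulkier esters give higher enantioselectivity in the rhodium step that follows.

Step 4
Reactants: 6 propan-2-yl (2E)-6-oxohept-2-enoate; 3 alkenylboronate
Product: 7 propan-2-yl (3S)-3-[(2E)-4-[(4-methoxyphenyl)methoxy]but-2-en-2-yl]-6-oxoheptanoate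
Conditions: 3 (2.5 equiv), Rh(acac)(C2H4)2 (3 mol %), (R)-BINAP (3.3 mol %), 1,4-dioxane/H2O (10:1), 100 °C
Reagents that add atoms: alkenylboronate 3, COc1ccc(COC/C=C(\C)B2OC(C)(C)C(C)(C)O2)cc1
Why: Rhodium-catalysed asymmetric conjugate addition of an organoboron reagent to an enoate (Hayashi–Miyaura reaction): the alkenyl group passes from boron to rhodium with retention of geometry, and the (R)-BINAP complex is expected to bind the E-enoate on its α-re face (the mirror image of the α-si preference of the S ligand), which sets C1' as S.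

Step 5
Reactants: 7 keto ester
Product: 8 (3S)-3-[(2E)-4-[(4-methoxyphenyl)methoxy]but-2-en-2-yl]heptane-1,6-diol (both C6 carbinol epimers)
Conditions: LiAlH4 (2.5 equiv), THF, 0 °C to rt
Reagents that add atoms: none
Why: Hydride reduction of ester and ketone together with LiAlH4 avoids having to distinguish the two carbonyls; the configuration of the new secondary carbinol is irrelevant because it is oxidised in the next step.

Step 6
Reactants: 8 diol
Product: 9 (3S)-3-[(2E)-4-[(4-methoxyphenyl)methoxy]but-2-en-2-yl]-6-oxoheptanal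
Conditions: Dess–Martin periodinane (3 equiv), NaHCO3, CH2Cl2, 0 °C to rt; used at once
Reagents that add atoms: none
Why: Dess–Martin oxidation converts the primary and the secondary alcohol into aldehyde and methyl ketone in one operation under buffered, non-basic conditions, so the keto-aldehyde should not undergo aldol closure and C1' (not α to a carbonyl) cannot epimerise.

Step 7
Reactants: 9 (3S)-3-alkenyl-6-oxoheptanal
Product: 10 (2R,5S)-2-hydroxy-5-[(2E)-4-[(4-methoxyphenyl)methoxy]but-2-en-2-yl]-2-methylcyclohexan-1-one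
Conditions: cis-2-(pentafluorophenyl)-5a,10b-dihydro-4H,6H-indeno[2,1-b][1,2,4]triazolo[4,3-d][1,4]oxazin-2-ium tetrafluoroborate (15 mol %, the enantiomer that gives (2R,5S)-10), Et3N (15 mol %), toluene (0.05 M), rt, argon
Reagents that add atoms: none
Why: The triazolylidene adds to the C5' aldehyde, proton transfer gives the nucleophilic enaminol (Breslow intermediate), its C5' carbon attacks the C4' ketone, and loss of the carbene leaves the C5' ketone beside the new tertiary carbinol. The closest known reaction type is the carbene-catalysed intramolecular crossed aldehyde–ketone benzoin cyclisation of 1,6-keto-aldehydes to 2-hydroxy-2-alkylcyclohexanones. The cyclohexane ring closes in a 6-exo-trig mode (attack on the ketone carbon, its C=O exocyclic) through a chair that keeps the C1' alkenyl group equatorial. The new C4' centre (R: hydroxyl axial and cis to the side chain, methyl equatorial) is decided by which ketone face is attacked; the remote C1' centre only fixes the chair, so this choice is left to the chiral catalyst, and the enantiomer that reinforces the chair preference is found by trial. The chemoselectivity needed is crossed acyloin formation instead of aldol or aldehyde dimerisation; it is secured because only the aldehyde can become an acyl anion, the ketone is the sole electrophile within six-ring reach at this dilution, and triethylamine is too weak to enolise the keto-aldehyde towards the competing cyclopentane aldols. C1' cannot epimerise because it is not α to either carbonyl.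

Step 8
Reactants: 10 α-ketol
Product: 11 (1R,2R,4S)-4-[(2E)-4-[(4-methoxyphenyl)methoxy]but-2-en-2-yl]-1-methylcyclohexane-1,2-diol
Conditions: Me4NBH(OAc)3 (5 equiv), MeCN/AcOH (1:1), −30 to 0 °C
Reagents that add atoms: none
Why: Hydroxyl-directed triacetoxyborohydride reduction (Evans–Saksena type): the axial C4' hydroxyl binds boron and delivers hydride to the same face of the C5' carbonyl, so the new C5' hydroxyl should end trans to it, giving the trans-diaxial diol.

Step 9
Reactants: 11 trans-diol
Product: 12 (1R,2R,5S)-2-hydroxy-5-[(2E)-4-[(4-methoxyphenyl)methoxy]but-2-en-2-yl]-2-methylcyclohexyl chloromethanesulfonate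
Conditions: ClCH2SO2Cl (1.3 equiv), pyridine (5 equiv), CH2Cl2, 0 °C
Reagents that add atoms: chloromethanesulfonyl chloride, ClCS(Cl)(=O)=O
Why: Chemoselective sulfonylation of the secondary hydroxyl (the tertiary one is inert) with a weak base that should not trigger epoxide closure; the chloromethanesulfonate is a far better leaving group than a mesylate yet isolable.

Step 10
Reactants: 12 hydroxy chloromethanesulfonate
Product: 13 (1R,2S,4S)-2-bromo-4-[(2E)-4-[(4-methoxyphenyl)methoxy]but-2-en-2-yl]-1-methylcyclohexan-1-ol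
Conditions: LiBr (10 equiv), DMF, 45 °C
Reagents that add atoms: lithium bromide, [Li+].[Br-]
Why: SN2 displacement with inversion: bromide attacks C5' anti to the axial sulfonate, the un-ionised neighbouring hydroxyl being a poor internal nucleophile under these neutral conditions and able to hydrogen-bond the incoming bromide, so bromine should end equatorial and cis to the C4' hydroxyl.

Step 11
Reactants: 13 bromohydrin
Product: 14 {[(1R,2S,4S)-2-bromo-4-[(2E)-4-[(4-methoxyphenyl)methoxy]but-2-en-2-yl]-1-methylcyclohexyl]oxy}triethylsilane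
Conditions: TESOTf (1.5 equiv), 2,6-lutidine (3 equiv), CH2Cl2, −78 to 0 °C
Reagents that add atoms: triethylsilyl trifluoromethanesulfonate, CC[Si](CC)(CC)OS(=O)(=O)C(F)(F)F
Why: Silyl triflate silylation of a hindered tertiary alcohol with a non-nucleophilic base; masking it prevents alkoxide formation, and the ring contraction that the alkoxide of a cis-bromohydrin can undergo, in the basic Wittig step.

Step 12
Reactants: 14 PMB ether
Product: 15 (2E)-3-[(1S,3S,4R)-3-bromo-4-methyl-4-(triethylsilyloxy)cyclohexyl]but-2-en-1-ol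
Conditions: DDQ (1.3 equiv), CH2Cl2/pH 7 phosphate buffer (10:1), 0 °C
Reagents that add atoms: none
Why: Oxidative PMB ether cleavage by DDQ (oxidation to the benzylic oxocarbenium ion, hydrolysed by the buffer) should leave the silyl ether, the alkyl bromide and the trisubstituted alkene untouched.

Step 13
Reactants: 15 allylic alcohol
Product: 16 {[(1R,2S,4S)-2-bromo-4-[(2E)-4-bromobut-2-en-2-yl]-1-methylcyclohexyl]oxy}triethylsilane
Conditions: CBr4 (1.3 equiv), PPh3 (1.4 equiv), 2,6-lutidine (0.2 equiv), CH2Cl2, −20 to 0 °C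
Reagents that add atoms: carbon tetrabromide, BrC(Br)(Br)Br
Why: Appel reaction: the primary allylic alcohol is converted through its alkoxyphosphonium salt into the bromide by direct SN2 at unhindered C8, with no allylic shift towards the fully substituted C10 and no change of alkene geometry expected.

Step 14
Reactants: 16 allylic bromide
Product: 17 tributyl[(2E)-3-[(1S,3S,4R)-3-bromo-4-methyl-4-(triethylsilyloxy)cyclohexyl]but-2-en-1-yl]phosphonium bromide
Conditions: PBu3 (1.1 equiv), MeCN, rt
Reagents that add atoms: tributylphosphine, CCCCP(CCCC)CCCC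
Why: Quaternisation (SN2) of tributylphosphine by the allylic bromide at room temperature; the hindered secondary ring bromide should not react under these conditions.

Step 15
Reactants: 18 (R)-2-methylglycidol [(2R)-(2-methyloxiran-2-yl)methanol]; 19 allylmagnesium bromide
Product: 20 (2S)-2-methylhex-5-ene-1,2-diol
Conditions: 19 (3 equiv), CuBr·SMe2 (10 mol %), THF, −40 to 0 °C; aq NH4Cl
Reagents that add atoms: allylmagnesium bromide 19, C=CC[Mg]Br
Why: Copper-catalysed Grignard opening of a 2,2-disubstituted epoxide at its CH2 terminus (SN2) leaves the quaternary stereocentre from the chiral pool untouched; the first equivalent of Grignard reagent only deprotonates the hydroxyl, and the descriptor changes from R to S only because the CIP priorities change.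

Step 16
Reactants: 20 (2S)-2-methylhex-5-ene-1,2-diol; 21 2-methylbut-2-ene
Product: 22 (2S)-2,6-dimethylhept-5-ene-1,2-diol
Conditions: second-generation Grubbs catalyst (3 mol %), 21 (20 equiv), CH2Cl2, 40 °C (sealed tube)
Reagents that add atoms: 2-methylbut-2-ene 21, CC=C(C)C
Why: Olefin cross-metathesis of the terminal alkene with 2-methylbut-2-ene transfers an isopropylidene unit and installs the trisubstituted C2=C3 alkene, a standard prenyl end-group synthesis that tolerates free hydroxyls.

Step 17
Reactants: 22 (2S)-2,6-dimethylhept-5-ene-1,2-diol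
Product: 23 (2S)-2,6-dimethyl-1,2-bis(triethylsilyloxy)hept-5-ene
Conditions: TESOTf (2.5 equiv), 2,6-lutidine (4 equiv), CH2Cl2, −78 to 0 °C
Reagents that add atoms: triethylsilyl trifluoromethanesulfonate, CC[Si](CC)(CC)OS(=O)(=O)C(F)(F)F
Why: Exhaustive silylation with the silyl triflate, needed because the tertiary hydroxyl does not react with the silyl chloride.

Step 18
Reactants: 23 bis(triethylsilyl) ether
Product: 24 (2S)-2,6-dimethyl-2-(triethylsilyloxy)hept-5-enal
Conditions: (COCl)2 (4 equiv), DMSO (8 equiv), CH2Cl2, −78 to −30 °C; then Et3N, −78 °C to rt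
Reagents that add atoms: none
Why: Swern oxidation applied directly to the bis-silyl ether: the chlorosulfonium salt attacks only the primary silyl ether oxygen, which is desilylated and oxidised to the aldehyde while the tertiary silyl ether stays; the α-quaternary aldehyde cannot epimerise.

Step 19
Reactants: 17 allylic phosphonium bromide; 24 (2S)-2,6-dimethyl-2-(triethylsilyloxy)hept-5-enal
Product: 26 triethyl{[(1R,2S,4S)-2-bromo-4-[(2E,4E,6S)-6,10-dimethyl-6-(triethylsilyloxy)undeca-2,4,9-trien-2-yl]-1-methylcyclohexyl]oxy}silane, via phosphonium ylide 25 (not isolated)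
Conditions: KN(SiMe3)2 (1.0 equiv), THF, −78 °C; then 24 (1.2 equiv), −78 to 0 °C
Reagents that add atoms: aldehyde 24, CC(C)=CCC[C@](C)(O[Si](CC)(CC)CC)C=O
Why: Wittig olefination with a semi-stabilised allylic trialkylphosphonium ylide, a class that gives E alkenes with aldehydes (reinforced here by the α-quaternary aldehyde) and keeps the geometry of the ylide's own trisubstituted alkene, should form the E C7=C8 bond and complete the E,E-diene; one equivalent of base deprotonates only C8 because both hydroxyls are silylated.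

Step 20
Reactants: 26 bis(triethylsilyl) ether of the target
Product: 27 (1R,2S,4S)-2-bromo-4-[(2E,4E,6S)-6-hydroxy-6,10-dimethylundeca-2,4,9-trien-2-yl]-1-methylcyclohexan-1-ol (CNP0308936.2)
Conditions: Bu4NF/AcOH (1:1, 6 equiv), THF, 0 °C to rt
Reagents that add atoms: none
Why: Fluoride-mediated cleavage of both tertiary triethylsilyl ethers under acetic acid buffering avoids a free alkoxide next to the bromide (ring contraction) and avoids acid strong enough to ionise the dienylic tertiary carbinol.

**Compound list**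

1 | but-2-yn-1-ol | CC#CCO | starting material
2 | 1-[(but-2-yn-1-yloxy)methyl]-4-methoxybenzene | CC#CCOCc1ccc(OC)cc1 | intermediate
3 | 2-[(2Z)-4-[(4-methoxyphenyl)methoxy]but-2-en-2-yl]-4,4,5,5-tetramethyl-1,3,2-dioxaborolane | COc1ccc(COC/C=C(\C)B2OC(C)(C)C(C)(C)O2)cc1 | intermediate
4 | hex-5-en-2-one | C=CCCC(C)=O | starting material
5 | propan-2-yl prop-2-enoate (isopropyl acrylate) | C=CC(=O)OC(C)C | starting material
6 | propan-2-yl (2E)-6-oxohept-2-enoate | CC(=O)CC/C=C/C(=O)OC(C)C | intermediate
7 | propan-2-yl (3S)-3-[(2E)-4-[(4-methoxyphenyl)methoxy]but-2-en-2-yl]-6-oxoheptanoate | COc1ccc(COC/C=C(\C)[C@H](CC(=O)OC(C)C)CCC(C)=O)cc1 | intermediate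
8 | (3S)-3-[(2E)-4-[(4-methoxyphenyl)methoxy]but-2-en-2-yl]heptane-1,6-diol (C6 epimers) | COc1ccc(COC/C=C(\C)[C@H](CCO)CCC(C)O)cc1 | intermediate
9 | (3S)-3-[(2E)-4-[(4-methoxyphenyl)methoxy]but-2-en-2-yl]-6-oxoheptanal | COc1ccc(COC/C=C(\C)[C@H](CC=O)CCC(C)=O)cc1 | intermediate
10 | (2R,5S)-2-hydroxy-5-[(2E)-4-[(4-methoxyphenyl)methoxy]but-2-en-2-yl]-2-methylcyclohexan-1-one | COc1ccc(COC/C=C(\C)[C@H]2CC[C@@](C)(O)C(=O)C2)cc1 | intermediate
11 | (1R,2R,4S)-4-[(2E)-4-[(4-methoxyphenyl)methoxy]but-2-en-2-yl]-1-methylcyclohexane-1,2-diol | COc1ccc(COC/C=C(\C)[C@H]2CC[C@@](C)(O)[C@H](O)C2)cc1 | intermediate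
12 | (1R,2R,5S)-2-hydroxy-5-[(2E)-4-[(4-methoxyphenyl)methoxy]but-2-en-2-yl]-2-methylcyclohexyl chloromethanesulfonate | COc1ccc(COC/C=C(\C)[C@H]2CC[C@@](C)(O)[C@H](OS(=O)(=O)CCl)C2)cc1 | intermediate
13 | (1R,2S,4S)-2-bromo-4-[(2E)-4-[(4-methoxyphenyl)methoxy]but-2-en-2-yl]-1-methylcyclohexan-1-ol | COc1ccc(COC/C=C(\C)[C@H]2CC[C@@](C)(O)[C@@H](Br)C2)cc1 | intermediate
14 | {[(1R,2S,4S)-2-bromo-4-[(2E)-4-[(4-methoxyphenyl)methoxy]but-2-en-2-yl]-1-methylcyclohexyl]oxy}triethylsilane | COc1ccc(COC/C=C(\C)[C@H]2CC[C@@](C)(O[Si](CC)(CC)CC)[C@@H](Br)C2)cc1 | intermediate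
15 | (2E)-3-[(1S,3S,4R)-3-bromo-4-methyl-4-(triethylsilyloxy)cyclohexyl]but-2-en-1-ol | OC/C=C(\C)[C@H]1CC[C@@](C)(O[Si](CC)(CC)CC)[C@@H](Br)C1 | intermediate
16 | {[(1R,2S,4S)-2-bromo-4-[(2E)-4-bromobut-2-en-2-yl]-1-methylcyclohexyl]oxy}triethylsilane | BrC/C=C(\C)[C@H]1CC[C@@](C)(O[Si](CC)(CC)CC)[C@@H](Br)C1 | intermediate
17 | tributyl[(2E)-3-[(1S,3S,4R)-3-bromo-4-methyl-4-(triethylsilyloxy)cyclohexyl]but-2-en-1-yl]phosphonium bromide | CCCC[P+](CCCC)(CCCC)C/C=C(\C)[C@H]1CC[C@@](C)(O[Si](CC)(CC)CC)[C@@H](Br)C1.[Br-] | intermediate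
18 | (R)-2-methylglycidol, (2R)-(2-methyloxiran-2-yl)methanol | C[C@@]1(CO)CO1 | starting material
19 | allylmagnesium bromide | C=CC[Mg]Br | starting material
20 | (2S)-2-methylhex-5-ene-1,2-diol | C=CCC[C@](C)(O)CO | intermediate
21 | 2-methylbut-2-ene | CC=C(C)C | starting material
22 | (2S)-2,6-dimethylhept-5-ene-1,2-diol | CC(C)=CCC[C@](C)(O)CO | intermediate
23 | (2S)-2,6-dimethyl-1,2-bis(triethylsilyloxy)hept-5-ene | CC(C)=CCC[C@](C)(O[Si](CC)(CC)CC)CO[Si](CC)(CC)CC | intermediate
24 | (2S)-2,6-dimethyl-2-(triethylsilyloxy)hept-5-enal | CC(C)=CCC[C@](C)(O[Si](CC)(CC)CC)C=O | intermediate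
25 | tributylphosphonium ylide of 17 (C8 carbanion), not isolated | CCCC[P+](CCCC)(CCCC)[CH-]/C=C(\C)[C@H]1CC[C@@](C)(O[Si](CC)(CC)CC)[C@@H](Br)C1 | intermediate
26 | triethyl{[(1R,2S,4S)-2-bromo-4-[(2E,4E,6S)-6,10-dimethyl-6-(triethylsilyloxy)undeca-2,4,9-trien-2-yl]-1-methylcyclohexyl]oxy}silane | CC(C)=CCC[C@](C)(O[Si](CC)(CC)CC)/C=C/C=C(\C)[C@H]1CC[C@@](C)(O[Si](CC)(CC)CC)[C@@H](Br)C1 | intermediate
27 | (1R,2S,4S)-2-bromo-4-[(2E,4E,6S)-6-hydroxy-6,10-dimethylundeca-2,4,9-trien-2-yl]-1-methylcyclohexan-1-ol | CC(C)=CCC[C@](C)(O)/C=C/C=C(\C)[C@H]1CC[C@@](C)(O)[C@@H](Br)C1 | target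

**Step count**

Total: 20 steps. Longest linear sequence: 15 steps (steps 1, 2, 4–14, 19, 20).

**Steps most likely to fail**

1. Step 7. What may go wrong: the catalyst may not control which face of the C4' ketone is attacked, because the remote C1' centre gives little bias, so the C4' epimer would be co-formed; base-mediated aldol closure to cyclopentanes may also compete. Fallback: setting out from keto-aldehyde 9, SmI2 (2.5 equiv) with t-BuOH in THF at −78 °C would close the same C4'–C5' bond by reductive ketyl–carbonyl (pinacol) cyclisation through a samarium-bridged chair, giving the cis-diol (1R,2S,4S)-4-[(2E)-4-[(4-methoxyphenyl)methoxy]but-2-en-2-yl]-1-methylcyclohexane-1,2-diol F1 (any C4' epimer would be separated at this stage). Oxidation of its secondary hydroxyl with SO3·pyridine, DMSO and i-Pr2NEt then returns the route at ketol 10.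

2. Step 10. What may go wrong: E2 elimination towards the C5'=C6' alkene, or internal displacement by the neighbouring hydroxyl (epoxide, then reopening with net retention), may outrun the hindered SN2 at C5'. Fallback: setting out from diol 11, both hydroxyls are silylated (TESOTf, 2,6-lutidine) to (1R,2R,4S)-4-[(2E)-4-[(4-methoxyphenyl)methoxy]but-2-en-2-yl]-1-methyl-1,2-bis(triethylsilyloxy)cyclohexane F2. The less hindered secondary silyl ether is then cleaved (PPTS, MeOH/CH2Cl2, 0 °C) to (1R,2R,5S)-5-[(2E)-4-[(4-methoxyphenyl)methoxy]but-2-en-2-yl]-2-methyl-2-(triethylsilyloxy)cyclohexan-1-ol F3. Its free C5' hydroxyl is replaced by bromide with inversion through the alkoxyphosphonium salt (Appel-type deoxybromination, tri-n-octylphosphine, CBr4, toluene, 70 °C). This mode of activation has a neutral phosphine oxide leaving group and no free neighbouring hydroxyl, and it gives silyl ether 14, where the route is rejoined.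

3. Step 4. What may go wrong: slow transmetalation and protodeboronation of the hindered, α-substituted alkenylboronate, or eroded enantioselectivity on the acyclic enoate. Fallback (auxiliary-controlled cuprate addition): setting out from hex-5-en-2-one 4, the ketone is masked as 2-(but-3-en-1-yl)-2-methyl-1,3-dioxolane F4 (ethylene glycol, TsOH). Cross-metathesis with (R)-3-acryloyl-4-phenyl-1,3-oxazolidin-2-one (second-generation Grubbs catalyst) gives (4R)-3-[(2E)-5-(2-methyl-1,3-dioxolan-2-yl)pent-2-enoyl]-4-phenyl-1,3-oxazolidin-2-one F5. Boronate 3 is converted with retention of geometry (NaOH, then I2) into 1-{[(2E)-3-iodobut-2-en-1-yl]oxymethyl}-4-methoxybenzene F6. After iodine–lithium exchange (t-BuLi, −78 °C) and transmetalation (MgBr2·OEt2, CuBr·SMe2), F6 should add to F5 anti to the phenyl group of the chelated imide, giving (4R)-3-[(3S)-3-[(2E)-4-[(4-methoxyphenyl)methoxy]but-2-en-2-yl]-5-(2-methyl-1,3-dioxolan-2-yl)pentanoyl]-4-phenyl-1,3-oxazolidin-2-one F7. LiBH4 removes the auxiliary to give (3S)-3-[(2E)-4-[(4-methoxyphenyl)methoxy]but-2-en-2-yl]-5-(2-methyl-1,3-dioxolan-2-yl)pentan-1-ol F8. Aqueous PPTS in acetone unmasks the ketone to (5S)-7-hydroxy-5-[(2E)-4-[(4-methoxyphenyl)methoxy]but-2-en-2-yl]heptan-2-one F9, and Dess–Martin oxidation returns the route at keto-aldehyde 9.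

**Further compounds**

F1 | step 7 | (1R,2S,4S)-4-[(2E)-4-[(4-methoxyphenyl)methoxy]but-2-en-2-yl]-1-methylcyclohexane-1,2-diol | COc1ccc(COC/C=C(\C)[C@H]2CC[C@@](C)(O)[C@@H](O)C2)cc1
F2 | step 10 | (1R,2R,4S)-4-[(2E)-4-[(4-methoxyphenyl)methoxy]but-2-en-2-yl]-1-methyl-1,2-bis(triethylsilyloxy)cyclohexane | COc1ccc(COC/C=C(\C)[C@H]2CC[C@@](C)(O[Si](CC)(CC)CC)[C@H](O[Si](CC)(CC)CC)C2)cc1
F3 | step 10 | (1R,2R,5S)-5-[(2E)-4-[(4-methoxyphenyl)methoxy]but-2-en-2-yl]-2-methyl-2-(triethylsilyloxy)cyclohexan-1-ol | COc1ccc(COC/C=C(\C)[C@H]2CC[C@@](C)(O[Si](CC)(CC)CC)[C@H](O)C2)cc1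
F4 | step 4 | 2-(but-3-en-1-yl)-2-methyl-1,3-dioxolane | CC1(CCC=C)OCCO1
F5 | step 4 | (4R)-3-[(2E)-5-(2-methyl-1,3-dioxolan-2-yl)pent-2-enoyl]-4-phenyl-1,3-oxazolidin-2-one | CC1(CC/C=C/C(=O)N2[C@H](c3ccccc3)COC2=O)OCCO1
F6 | step 4 | 1-{[(2E)-3-iodobut-2-en-1-yl]oxymethyl}-4-methoxybenzene | COc1ccc(COC/C=C(\C)I)cc1
F7 | step 4 | (4R)-3-[(3S)-3-[(2E)-4-[(4-methoxyphenyl)methoxy]but-2-en-2-yl]-5-(2-methyl-1,3-dioxolan-2-yl)pentanoyl]-4-phenyl-1,3-oxazolidin-2-one | COc1ccc(COC/C=C(\C)[C@H](CC(=O)N2[C@H](c3ccccc3)COC2=O)CCC4(C)OCCO4)cc1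
F8 | step 4 | (3S)-3-[(2E)-4-[(4-methoxyphenyl)methoxy]but-2-en-2-yl]-5-(2-methyl-1,3-dioxolan-2-yl)pentan-1-ol | COc1ccc(COC/C=C(\C)[C@H](CCO)CCC2(C)OCCO2)cc1
F9 | step 4 | (5S)-7-hydroxy-5-[(2E)-4-[(4-methoxyphenyl)methoxy]but-2-en-2-yl]heptan-2-one | COc1ccc(COC/C=C(\C)[C@H](CCO)CCC(C)=O)cc1
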